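Write down the balance of the reagent, which is charged in the smaller amount (the limiting reagent): taking one reagent per product, the share R of its charge still left is 1 − P/E, with P the product in percent of starting material charged and E the equivalents.

common to all: catalyst 0.23 mol%; added ligand 1.2 mM

| flask | starting material | reagent | remark |
|---|---|---|---|
| theta | 0.10 M | 0.95 equiv | the very flask that is asked about, followed so far |
| alpha | 0.15 M | 0.95 equiv | run made earlier |
| flask | 0.10 M | 0.950 equiv |  |

| run | time / d | product / % |
|---|---|---|
| theta | 0.625 | 6.6 |
| theta | 1.25 | 13.3 |
| theta | 2.08 | 16.5 |
| theta | 2.50 | 17.6 |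
| theta | 3.00 | 18.1 |
| theta | 4.00 | 20.3 |
| theta | 5.00 | 20.3 |
| alpha | 2.00 | 27.6 |
| alpha | 4.00 | 31.5 |
| alpha | 6.00 | 32.8 |
| alpha | 8.00 | 33.6 |
| alpha | 10.0 | 33.8 |
| alpha | 12.0 | 33.7 |
| alpha | 15.0 | 32.8 |

(standard deviation of a reading: 0.5 percentage points)

1. factor on the rate of making product when 50 % of the starting material are converted if catalyst is charged twice over
2. factor on the rate when 50 % of the starting material are converted if catalyst is charged at 0.025 mol% instead

- what has left starting material counts as converted, also if it is not yet product

At the plateaus R is 78.6 % in theta and 64.4 % in alpha, so neither stop is the reagent running out, and I suspect the working catalyst is what fades. If the rate falls by a fixed proportion each day, the gap between P and its plateau F shrinks the same way, and one reading gives the time constant of that fall as t/ln(F/(F − P)). Theta at 1.25 d gives 1.17 d; this is the loss time τ.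

Now take the neighbour, alpha, with 0.15 M of starting material instead of 0.10 M but the same 1.2 mM of added ligand. Its plateau and this τ give 27.6 % at 2.00 d, and the reading is 27.6 %. So one clock serves both, and the concentration they share is that of the added ligand, which I suspect takes up catalyst: it stands at 5.22 times the catalyst charge in theta and 3.48 times in alpha.

My rule is that the rate scales with the catalyst charged times the share still working when 50 % is converted. More catalyst gets there sooner, with more of it working, so I commit to a factor above 2 for doubling. The smaller loading gets there later, so I commit to a factor below its charge ratio, 0.109.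

The forecast gives 1.65 and 0.17, on this ground: “Sub-first order suggests a resting dimer or reservoir”. The flask gives 2.26 and 0.00535.

    starting material + catalyst ⇌ catalyst + intermediate (K = 3.80, k = 440 M⁻¹ h⁻¹)
    reagent + catalyst + intermediate ⇌ catalyst + product (K = 7.30 M⁻¹, k = 770 M⁻² h⁻¹)
    catalyst + added ligand ⇌ idle complex (K = 21000 M⁻¹, k = 23.0 M⁻¹ h⁻¹)

In the theta flask 50 % is converted at 0.363 d, with 79.1 % of the catalyst free, where τ gives 73.3 %. In the theta flask the half-life of the reagent by the forward rate of its step alone is 4.9 d at 0.266 d, longer than τ, and intermediate is then made 8.01 times as fast as it is used up. At 15.0 d the theta flask holds 59.7 % intermediate and 23.9 % product, with 95.4 % of the catalyst as idle complex, and the balance gives 74.8 % of the reagent, against 75 % left.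

The data stem from a simulated flask on assumed constants; noise was put on by code.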